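**Plan**
- Retrosynthetic cuts, in order: (i) the two benzyl O–C bonds and the saturation of both two-carbon bridges, all returned by one final hydrogenation; (ii) the bond between the para-phenylene ring B and the bridge carbon remote from the hydroquinone ring A; (iii) the C=C of the bridge between rings C and D; (iv) the diaryl ether O–C(ring B) bond.
- Enabling feature: in ring A the hydroxyl oxygen ortho to the bridge, the two ring carbons between them and the two bridge carbons are the atoms O1–C7a–C3a–C3–C2 of a furan ring. 5-(Benzyloxy)benzofuran is therefore a masked 2-(2,5-dihydroxyphenyl)ethyl unit whose O1–C2 bond nickel can open with an aryl Grignard reagent.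
- Forward order: diaryl ether (Chan–Lam), then the E-stilbene bridge between rings C and D (Horner–Wadsworth–Emmons), then the arylmagnesium bromide opens the benzofuran (forming the ring B–carbon bond and freeing the ortho phenol), then one hydrogenation saturates both bridges and removes both benzyl groups.
- Stereochemistry: the target has no stereocentre. The E (olefination) and Z (ring opening) alkene geometries are transient and are erased in the last step.

Key step: step 4

Remark on the chemistry: compounds 1, 2, 4 and 6 are taken as catalogue materials.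

**Step 1**
Reactants: 1 4-(benzyloxy)-3-hydroxybenzaldehyde; 2 (4-bromophenyl)boronic acid
Product: 3 4-(benzyloxy)-3-(4-bromophenoxy)benzaldehyde
Conditions: 2 (2 equiv), Cu(OAc)2 (20 mol%), pyridine, 4 Å MS, O2 (1 atm), CH2Cl2, rt
Reagents that add atoms: none
Why: Chan–Lam oxidative O-arylation (copper phenoxide, transmetalation from boron, C–O reductive elimination) runs at room temperature, so the aryl bromide, the aldehyde and the benzyl ether should stay intact.

**Step 2**
Reactants: 3 4-(benzyloxy)-3-(4-bromophenoxy)benzaldehyde; 4 diethyl (3-methoxybenzyl)phosphonate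
Product: 5 1-(benzyloxy)-2-(4-bromophenoxy)-4-[(E)-2-(3-methoxyphenyl)ethenyl]benzene
Conditions: KOtBu, THF, 0 °C to rt; then 1 M HCl work-up
Reagents that add atoms: none
Why: Horner–Wadsworth–Emmons olefination of an aryl aldehyde with a benzylic phosphonate anion should give the E-stilbene as a single isomer and does not touch the aryl bromide.

**Step 3**
Reactants: 6 1-benzofuran-5-ol
Product: 7 5-(benzyloxy)-1-benzofuran
Conditions: BnBr, K2CO3, DMF, rt
Reagents that add atoms: benzyl bromide, BrCc1ccccc1
Why: Williamson etherification of the phenoxide protects the 5-hydroxyl with a group that the final hydrogenation removes.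

**Step 4**
Reactants: 5 1-(benzyloxy)-2-(4-bromophenoxy)-4-[(E)-2-(3-methoxyphenyl)ethenyl]benzene; 7 5-(benzyloxy)-1-benzofuran
Product: 10 4-(benzyloxy)-2-[(Z)-2-{4-[2-(benzyloxy)-5-[(E)-2-(3-methoxyphenyl)ethenyl]phenoxy]phenyl}ethenyl]phenol, via arylmagnesium bromide 8 (not isolated), via bromomagnesium phenolate 9 (not isolated)
Conditions: (i) Mg turnings (I2 cat.), THF, 50 °C; (ii) 7 (1.5 equiv), NiCl2(PPh3)2 (10 mol%), toluene/THF, 80 °C; (iii) 1 M HCl, 0 °C
Reagents that add atoms: none
Why: Ni(0), formed from the precatalyst and a little of Grignard reagent 8, should bind the C2=C3 π bond of 7 and insert into the O1–C2 enol-ether bond to give an alkenylnickel phenolate; transmetalation with 8 passes the phenolate to magnesium (9) and the aryl group to nickel, and reductive elimination forms the aryl–C2 bond. The closest known reaction type is the nickel-catalysed Kumada-type cross-coupling of enol ethers with C(sp2)–O cleavage, known as the arylative ring opening of benzofurans by aryl Grignard reagents to 2-hydroxystilbenes. No ring is closed: the furan ring (O1, C2, C3, C3a, C7a) is opened, which frees the ortho phenol oxygen and leaves C2 and C3 as the two bridge carbons. No stereocentre is formed; the cis geometry fixed by the former ring should be retained (Z), and step 5 erases it in any case. The selectivity needed is among C–O bonds (furan O1–C2 against aryl–OMe, aryl–OBn, benzyl–O and the diaryl ether), and it is secured because only O1–C2 is an enol-ether bond activated by π-coordination that releases a phenolate, while triphenylphosphine-ligated nickel is expected to leave unfused aryl ethers alone at this temperature. The inexpensive benzofuran is used in excess so that the advanced Grignard reagent is the limiting partner.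

**Step 5**
Reactants: 10 4-(benzyloxy)-2-[(Z)-2-{4-[2-(benzyloxy)-5-[(E)-2-(3-methoxyphenyl)ethenyl]phenoxy]phenyl}ethenyl]phenol
Product: 11 2-[2-(4-{2-hydroxy-5-[2-(3-methoxyphenyl)ethyl]phenoxy}phenyl)ethyl]benzene-1,4-diol
Conditions: H2 (1 atm), 10% Pd/C, EtOAc/MeOH, rt; filtration under argon
Reagents that add atoms: none
Why: Catalytic hydrogenation should saturate both stilbene double bonds and hydrogenolyse both benzyl aryl ethers in one operation, while the methyl ether and the diaryl ether are inert to Pd/C under these conditions.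

**Compound list**
1 | 4-(benzyloxy)-3-hydroxybenzaldehyde | O=Cc1ccc(OCc2ccccc2)c(O)c1 | starting material
2 | (4-bromophenyl)boronic acid | OB(O)c1ccc(Br)cc1 | starting material
3 | 4-(benzyloxy)-3-(4-bromophenoxy)benzaldehyde | O=Cc1ccc(OCc2ccccc2)c(Oc2ccc(Br)cc2)c1 | intermediate
4 | diethyl (3-methoxybenzyl)phosphonate | CCOP(=O)(Cc1cccc(OC)c1)OCC | starting material
5 | 1-(benzyloxy)-2-(4-bromophenoxy)-4-[(E)-2-(3-methoxyphenyl)ethenyl]benzene | COc1cccc(/C=C/c2ccc(OCc3ccccc3)c(Oc3ccc(Br)cc3)c2)c1 | intermediate
6 | 1-benzofuran-5-ol | Oc1ccc2occc2c1 | starting material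
7 | 5-(benzyloxy)-1-benzofuran | c1ccc(COc2ccc3occc3c2)cc1 | intermediate
8 | {4-[2-(benzyloxy)-5-[(E)-2-(3-methoxyphenyl)ethenyl]phenoxy]phenyl}magnesium bromide | COc1cccc(/C=C/c2ccc(OCc3ccccc3)c(Oc3ccc([Mg]Br)cc3)c2)c1 | intermediate
9 | bromomagnesium 4-(benzyloxy)-2-[(Z)-2-{4-[2-(benzyloxy)-5-[(E)-2-(3-methoxyphenyl)ethenyl]phenoxy]phenyl}ethenyl]phenolate | COc1cccc(/C=C/c2ccc(OCc3ccccc3)c(Oc3ccc(/C=C\c4cc(OCc5ccccc5)ccc4O[Mg]Br)cc3)c2)c1 | intermediate
10 | 4-(benzyloxy)-2-[(Z)-2-{4-[2-(benzyloxy)-5-[(E)-2-(3-methoxyphenyl)ethenyl]phenoxy]phenyl}ethenyl]phenol | COc1cccc(/C=C/c2ccc(OCc3ccccc3)c(Oc3ccc(/C=C\c4cc(OCc5ccccc5)ccc4O)cc3)c2)c1 | intermediate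
11 | 2-[2-(4-{2-hydroxy-5-[2-(3-methoxyphenyl)ethyl]phenoxy}phenyl)ethyl]benzene-1,4-diol | COc1cccc(CCc2ccc(O)c(Oc3ccc(CCc4cc(O)ccc4O)cc3)c2)c1 | target

**Count**
Total steps: 5. Longest linear sequence: 4 steps (1 → 3 → 5 → 10 → 11; steps 1, 2, 4 and 5).

**Steps most likely to fail**

Step 4. Magnesium insertion into the electron-rich aryl bromide may be sluggish and give homocoupling. Nickel may also insert into a benzyl–oxygen or aryl–OMe bond, or add too slowly to the electron-rich benzofuran, so that the Grignard reagent is lost to reduction and biaryl formation. The fallback is a Mizoroki–Heck coupling that forms the same aryl–carbon bond. It sets out from 5. Purchased 2,5-dihydroxybenzaldehyde (O=Cc1cc(O)ccc1O) is benzylated twice (BnBr, K2CO3, DMF) to 2,5-bis(benzyloxy)benzaldehyde F1. Wittig methylenation (Ph3PCH3Br, KOtBu, THF) converts this into 1,4-bis(benzyloxy)-2-ethenylbenzene F2. Coupling of 5 with F2 (Pd(OAc)2, P(o-tol)3, K2CO3, DMF, 100 °C) should give 1,4-bis(benzyloxy)-2-[(E)-2-{4-[2-(benzyloxy)-5-[(E)-2-(3-methoxyphenyl)ethenyl]phenoxy]phenyl}ethenyl]benzene F3. Hydrogenation of F3 under the conditions of step 5 removes three benzyl groups and saturates both alkenes, and the fallback comes back to the route at 11.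

Step 1. Transmetalation to the copper phenoxide of the ortho-alkoxy phenol may be slow, so that protodeboronation and oxidative homocoupling of the boronic acid consume the partner. The fallback is a metal-free O-arylation by ligand coupling at iodine(III): the potassium phenoxide of 1 (KOtBu, THF) is treated with bis(4-bromophenyl)iodonium triflate at rt to 40 °C. It sets out from 1 and comes back at 3 without any new intermediate.

Step 5. Hydrogenolysis of the benzyl ethers may stall through catalyst poisoning by traces of phosphine or nickel, and the hydroquinone may oxidise in air to the quinone during filtration. The fallback separates the two tasks and uses no heterogeneous catalyst. It sets out from 10. Diimide reduction (TsNHNH2, NaOAc, THF/H2O, reflux) saturates both alkenes to give 4-(benzyloxy)-2-[2-(4-{2-(benzyloxy)-5-[2-(3-methoxyphenyl)ethyl]phenoxy}phenyl)ethyl]phenol F4. BCl3 with pentamethylbenzene (CH2Cl2, −78 °C) then cleaves the two benzyl ethers while sparing the methyl ether, and the fallback comes back at 11.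

**Further compounds**
F1 | step 4 | 2,5-bis(benzyloxy)benzaldehyde | O=Cc1cc(OCc2ccccc2)ccc1OCc1ccccc1
F2 | step 4 | 1,4-bis(benzyloxy)-2-ethenylbenzene | C=Cc1cc(OCc2ccccc2)ccc1OCc1ccccc1
F3 | step 4 | 1,4-bis(benzyloxy)-2-[(E)-2-{4-[2-(benzyloxy)-5-[(E)-2-(3-methoxyphenyl)ethenyl]phenoxy]phenyl}ethenyl]benzene | COc1cccc(/C=C/c2ccc(OCc3ccccc3)c(Oc3ccc(/C=C/c4cc(OCc5ccccc5)ccc4OCc4ccccc4)cc3)c2)c1
F0 | step 1 | none | none
F4 | step 5 | 4-(benzyloxy)-2-[2-(4-{2-(benzyloxy)-5-[2-(3-methoxyphenyl)ethyl]phenoxy}phenyl)ethyl]phenol | COc1cccc(CCc2ccc(OCc3ccccc3)c(Oc3ccc(CCc4cc(OCc5ccccc5)ccc4O)cc3)c2)c1
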